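**Strategy.** The target is cut at the cis-fused dihydrofuran ring O7''–C3–C2–C8''–C7''. In this ring the C7''–C8'' edge of the flavonol A ring is bridged by O, C3 and C2 of the chromanone, which are the three atoms of a flavonol 2,3-epoxide. A kaempferol-derived 7,8-aryne is therefore inserted into the C2–O bond of enantioenriched tetra-O-benzylkaempferol 2,3-oxide. This one operation forms O7''–C7'' and C2–C8'', closes the ring and carries the epoxide configuration into both stereocentres. The partners are the (2R,3R)-epoxide and the 8-trimethylsilyl 7-triflate of 3,5,4'-tri-O-benzylkaempferol. Global hydrogenolysis then unveils the hemiketal.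

Key step: step 10

**Remarks**
- Numbering: chromanone unit O1, C2–C8a with aryl ring primed; flavonol unit doubly primed with aryl ring triply primed.
- Assumption for step 2: the sense of induction cannot be predicted for this substrate, so the catalyst antipode (both are commercial) is the one that a preliminary screen shows to give the (2R,3R)-epoxide.
- The precursor and product structures are mutually consistent. C3 changes descriptor from R in the epoxide to S in the product by CIP priority only; its spatial arrangement is unchanged.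
- Partial benzylation of kaempferol leaves the chelated 5-OH free, not the 7-OH. The 3,5,4'-tri-O-benzyl pattern is therefore reached through selective 7-O-deacetylation and a temporary 7-O-MOM group, and bromine is introduced on the 5,7-dialkoxy stage, where attack at C8 is the established course.
- Benzyl is kept on O3 of the epoxide: an acyl group there would invite acyl migration in the epoxide and participation at the C2 cation.

**Route**

Step 1
Reactants: 1 kaempferol; 2 benzyl bromide
Product: 3 3,5,7,4'-tetra-O-benzylkaempferol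
Conditions: BnBr (6 equiv), K2CO3, TBAI (cat.), DMF, 70 °C
Reagents that add atoms: benzyl bromide, BrCc1ccccc1
Why: Exhaustive Williamson etherification; the 7-, 4'- and 3-OH groups react readily and the hydrogen-bonded 5-OH follows with excess bromide, iodide catalysis and heat.

Step 2
Reactants: 3 3,5,7,4'-tetra-O-benzylkaempferol; 4 dimethyldioxirane
Product: 5 (2R,3R)-tetra-O-benzylkaempferol 2,3-oxide
Conditions: chiral (salen)Mn(III)Cl [N,N'-bis(3,5-di-tert-butylsalicylidene)-1,2-cyclohexanediamine complex, 10 mol %], DMDO in acetone, CH2Cl2, −20 → 0 °C; filtration through Et3N-deactivated silica, used at once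
Reagents that add atoms: dimethyldioxirane, CC1(C)OO1
Why: Jacobsen–Katsuki epoxidation with dimethyldioxirane as neutral terminal oxidant, a protocol established for the C2=C3 bond of chromones (isoflavones); the chiral oxo-manganese(V) species should deliver oxygen to one face of the planar enol-ether bond and so set C2 and C3 together (cis by necessity) under catalyst control, while acetone as the only by-product spares the acetal-like epoxide.

Step 3
Reactants: 1 kaempferol; 6 acetic anhydride
Product: 7 3,5,7,4'-tetra-O-acetylkaempferol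
Conditions: Ac2O, pyridine, DMAP (cat.), rt → 50 °C
Reagents that add atoms: acetic anhydride, CC(=O)OC(C)=O
Why: Standard peracetylation of phenols under nucleophilic catalysis, the chelated 5-OH included.

Step 4
Reactants: 7 3,5,7,4'-tetra-O-acetylkaempferol
Product: 8 3,5,4'-tri-O-acetylkaempferol (free 7-OH)
Conditions: PhSH, imidazole, NMP, 0 °C → rt
Reagents that add atoms: none
Why: Chemoselective thiolysis of an aryl ester; the 7-phenoxide, conjugated through the ring with the C4 carbonyl, is the best leaving group, so thiophenoxide should remove only the 7-O-acetyl group.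

Step 5
Reactants: 8 3,5,4'-tri-O-acetylkaempferol; 9 chloromethyl methyl ether
Product: 10 3,5,4'-tri-O-acetyl-7-O-methoxymethylkaempferol
Conditions: MOMCl, i-Pr2NEt, CH2Cl2, 0 °C → rt
Reagents that add atoms: chloromethyl methyl ether, COCCl
Why: O-alkylation of the only free and most acidic phenol to a MOM acetal under a hindered amine base, which leaves the aryl acetates untouched.

Step 6
Reactants: 10 3,5,4'-tri-O-acetyl-7-O-methoxymethylkaempferol; 2 benzyl bromide
Product: 12 3,5,4'-tri-O-benzyl-7-O-methoxymethylkaempferol, via 7-O-methoxymethylkaempferol 11 (not isolated)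
Conditions: K2CO3, MeOH/THF, rt, Ar; evaporate; BnBr, K2CO3, TBAI (cat.), DMF, 65 °C, Ar
Reagents that add atoms: benzyl bromide, BrCc1ccccc1
Why: Base-catalysed transesterification (Zemplén-type methanolysis) frees the three phenols and Williamson benzylation caps them, the MOM acetal being inert to base and the inert atmosphere preventing base-mediated oxygenation of the free flavonol 11.

Step 7
Reactants: 12 3,5,4'-tri-O-benzyl-7-O-methoxymethylkaempferol; 13 N-bromosuccinimide
Product: 14 8-bromo-3,5,4'-tri-O-benzyl-7-O-methoxymethylkaempferol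
Conditions: NBS (1.05 equiv), DMF, 0 °C → rt, dark
Reagents that add atoms: N-bromosuccinimide, O=C1CCC(=O)N1Br
Why: Electrophilic aromatic bromination; in 5,7-dialkoxyflavones the A ring is far more activated than the B ring, and C8 (between O1 and the 7-alkoxy group) is attacked in preference to the doubly flanked C6.

Step 8
Reactants: 14 8-bromo-3,5,4'-tri-O-benzyl-7-O-methoxymethylkaempferol
Product: 15 8-bromo-3,5,4'-tri-O-benzylkaempferol (free 7-OH)
Conditions: conc. HCl (cat.), MeOH/THF, 45 °C
Reagents that add atoms: none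
Why: Acid-catalysed acetal cleavage by transacetalisation to methanol; aryl benzyl ethers and the aryl bromide are stable to dilute acid.

Step 9
Reactants: 15 8-bromo-3,5,4'-tri-O-benzylkaempferol; 16 hexamethyldisilazane; 17 trifluoromethanesulfonic anhydride
Product: 20 3,5,4'-tri-O-benzyl-8-trimethylsilylkaempferol 7-triflate, via 8-bromo-7-O-trimethylsilyl ether 18 (not isolated), via lithium 8-trimethylsilyl-7-phenoxide 19 (not isolated)
Conditions: HMDS, THF, 65 °C, then evaporate; n-BuLi (1.1 equiv), THF, −100 → −78 °C; Tf2O, −78 → 0 °C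
Reagents that add atoms: hexamethyldisilazane, C[Si](C)(C)N[Si](C)(C)C; trifluoromethanesulfonic anhydride, O=S(=O)(OS(=O)(=O)C(F)(F)F)C(F)(F)F
Why: O-silylation, bromine–lithium exchange, retro-Brook 1,3-O→C silyl shift and O-triflation form the standard one-pot route from o-bromophenols to o-silylaryl triflates; at −100 °C the exchange and the intramolecular silyl shift should outrun addition of n-BuLi to the electron-rich, 5-O-shielded vinylogous-ester carbonyl.

Step 10
Reactants: 5 (2R,3R)-tetra-O-benzylkaempferol 2,3-oxide; 20 3,5,4'-tri-O-benzyl-8-trimethylsilylkaempferol 7-triflate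
Product: 22 (2R,3S)-hepta-O-benzyl ketal of the target, via 7'',8''-aryne 21 (not isolated)
Conditions: CsF (4 equiv), 4 Å MS, PhMe/MeCN (4:1), 40 °C; 20 (1.5 equiv) added by syringe pump
Reagents that add atoms: none
Why: Proposed new method: fluoride-induced 1,2-elimination of 20 gives aryne 21; the epoxide oxygen of 5 adds to C7'', the aryl oxonium so formed opens at C2–O to an oxocarbenium ion stabilised by O1 and the 4-benzyloxyphenyl ring, and the C8'' carbanion collapses on C2. The closest known reaction is the insertion of arynes into the benzylic C–O bond of simple aryl epoxides to give 2,3-dihydrobenzofurans; new here are a 2,3-dioxygenated α-keto epoxide and an aryne of this complexity. The dihydrofuran ring O7''–C3–C2–C8''–C7'' closes in a 5-exo-trig mode, the C8'' anion adding to the C2=O1+ carbon whose π bond lies outside the new ring. C3 is never touched and keeps its configuration; C2 is re-formed from a planar cation, but the two-atom C7''–O7'' tether lets C8'' reach only the face that held the epoxide oxygen, so the cis fusion and the 2R configuration follow from C3. Two selectivities are needed: oxygen attack at C7'' and not C8'', which the σ-withdrawing O1'' on C8a'' should secure by polarising the aryne as in 3-alkoxybenzynes and stabilising the C8'' carbanion; and ionisation at C2 and not C3, which the two donors on C2 should secure against the cation-destabilising C4 carbonyl next to C3. Slow generation of the aryne in the presence of the epoxide should limit its capture by benzyl ether and carbonyl oxygens.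

Step 11
Reactants: 22 (2R,3S)-hepta-O-benzyl ketal of the target
Product: 23 target biflavonoid (CNP0314633.1), (2R,3S)
Conditions: H2 (1 atm), Pd(OH)2/C, THF/EtOAc, rt
Reagents that add atoms: none
Why: Catalytic hydrogenolysis should cleave the six aryl benzyl ethers and the benzyl ketal, releasing the C3 oxygen as the hemiketal OH without breaking a bond at C3 (the cis ring fusion fixes its configuration), while the flavonol C2''=C3'' bond and the aryl ketones are not reduced under these mild conditions.

**Compound list**

1 | kaempferol | O=c1c(O)c(-c2ccc(O)cc2)oc2cc(O)cc(O)c12 | starting material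
2 | benzyl bromide | BrCc1ccccc1 | starting material
3 | 3,5,7,4'-tetra-O-benzylkaempferol | O=c1c(OCc2ccccc2)c(-c2ccc(OCc3ccccc3)cc2)oc2cc(OCc3ccccc3)cc(OCc3ccccc3)c12 | intermediate
4 | dimethyldioxirane | CC1(C)OO1 | starting material
5 | (2R,3R)-3,5,7-tris(benzyloxy)-2-[4-(benzyloxy)phenyl]-2,3-epoxychroman-4-one (tetra-O-benzylkaempferol 2,3-oxide) | O=C1c2c(OCc7ccccc7)cc(OCc7ccccc7)cc2O[C@]2(c3ccc(OCc7ccccc7)cc3)O[C@]12OCc7ccccc7 | intermediate
6 | acetic anhydride | CC(=O)OC(C)=O | starting material
7 | 3,5,7,4'-tetra-O-acetylkaempferol | CC(=O)Oc1ccc(cc1)-c1oc2cc(OC(C)=O)cc(OC(C)=O)c2c(=O)c1OC(C)=O | intermediate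
8 | 3,5,4'-tri-O-acetylkaempferol (free 7-OH) | CC(=O)Oc1ccc(cc1)-c1oc2cc(O)cc(OC(C)=O)c2c(=O)c1OC(C)=O | intermediate
9 | chloromethyl methyl ether | COCCl | starting material
10 | 3,5,4'-tri-O-acetyl-7-O-methoxymethylkaempferol | CC(=O)Oc1ccc(cc1)-c1oc2cc(OCOC)cc(OC(C)=O)c2c(=O)c1OC(C)=O | intermediate
11 | 7-O-methoxymethylkaempferol | COCOc1cc(O)c2c(c1)oc(-c1ccc(O)cc1)c(O)c2=O | intermediate (not isolated)
12 | 3,5,4'-tri-O-benzyl-7-O-methoxymethylkaempferol | COCOc1cc(OCc3ccccc3)c2c(c1)oc(-c1ccc(OCc3ccccc3)cc1)c(OCc1ccccc1)c2=O | intermediate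
13 | N-bromosuccinimide | O=C1CCC(=O)N1Br | starting material
14 | 8-bromo-3,5,4'-tri-O-benzyl-7-O-methoxymethylkaempferol | COCOc1cc(OCc3ccccc3)c2c(c1Br)oc(-c1ccc(OCc3ccccc3)cc1)c(OCc1ccccc1)c2=O | intermediate
15 | 8-bromo-3,5,4'-tri-O-benzylkaempferol (free 7-OH) | Oc1cc(OCc3ccccc3)c2c(c1Br)oc(-c1ccc(OCc3ccccc3)cc1)c(OCc1ccccc1)c2=O | intermediate
16 | hexamethyldisilazane | C[Si](C)(C)N[Si](C)(C)C | starting material
17 | trifluoromethanesulfonic anhydride | O=S(=O)(OS(=O)(=O)C(F)(F)F)C(F)(F)F | starting material
18 | 8-bromo-3,5,4'-tri-O-benzyl-7-O-trimethylsilylkaempferol | C[Si](C)(C)Oc1cc(OCc3ccccc3)c2c(c1Br)oc(-c1ccc(OCc3ccccc3)cc1)c(OCc1ccccc1)c2=O | intermediate (not isolated)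
19 | lithium 3,5,4'-tri-O-benzyl-8-trimethylsilylkaempferol-7-olate | [Li+].[O-]c1cc(OCc3ccccc3)c2c(c1[Si](C)(C)C)oc(-c1ccc(OCc3ccccc3)cc1)c(OCc1ccccc1)c2=O | intermediate (not isolated)
20 | 3,5,4'-tri-O-benzyl-8-trimethylsilylkaempferol 7-triflate | C[Si](C)(C)c1c(OS(=O)(=O)C(F)(F)F)cc(OCc7ccccc7)c2c(=O)c(OCc7ccccc7)c(-c3ccc(OCc7ccccc7)cc3)oc12 | intermediate
21 | 3,5,4'-tri-O-benzyl-7-deoxy-7,8-didehydrokaempferol (7,8-aryne) | O=C1C(OCc2ccccc2)=C(c2ccc(OCc3ccccc3)cc2)OC2=C1C(OCc1ccccc1)=CC#C2 | intermediate (not isolated)
22 | (2R,3S)-hepta-O-benzyl ketal of the target: cis-fused dihydrofuran O7''–C3–C2–C8''–C7'', benzyl ethers on O5, O7, O4', O3'', O5'', O4''' and a benzyl ketal on C3 | O=C1c2c(OCc7ccccc7)cc(OCc7ccccc7)cc2O[C@]2(c3ccc(OCc7ccccc7)cc3)c3c(cc(OCc7ccccc7)c4c(=O)c(OCc7ccccc7)c(-c5ccc(OCc7ccccc7)cc5)oc34)O[C@]12OCc7ccccc7 | intermediate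
23 | target (CNP0314633.1): (2R,3S) C2–C8''/C3–O7''-linked kaempferol dimer with C3 hemiketal | O=C1c2c(O)cc(O)cc2O[C@]2(c3ccc(O)cc3)c3c(cc(O)c4c(=O)c(O)c(-c5ccc(O)cc5)oc34)O[C@]12O | target

**Totals.** 11 steps in all. Longest linear sequence: 9 steps (steps 3–11, kaempferol → 23); the epoxide branch is 2 steps (steps 1–2).

**Steps most likely to fail, with fallbacks**

1. Step 10 (proposed new method). The aryne may be consumed by benzyl ether or carbonyl oxygens, or by self-reaction, before the weakly nucleophilic epoxide oxygen captures it; alternatively the zwitterion may be protonated before ring closure. The fallback makes the same two bonds by polar chemistry of known type. It sets out from 12 and 5 and rejoins the route at 23.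
   - MOM ether 12 is cleaved under the conditions of step 8 to 3,5,4'-tri-O-benzylkaempferol F1, whose C8'' is the nucleophilic position ortho to the free 7''-OH.
   - Epoxide 5 and F1 are treated with a catalytic acid in HFIP/CH2Cl2 (BF3·OEt2 or TfOH, −20 °C → rt). This should ionise the epoxide at C2, Friedel–Crafts attack of C8'' should form C2–C8'', and the C3 hemiketal released should exchange with the 7''-OH with loss of benzyl alcohol.
   - The product would be the (2R,3S)-hexa-O-benzyl hemiketal F2, cis-fused by necessity.
   - The C2 cation is planar and C3 passes through a ketone, so the epoxide configuration is not expected to survive. F2 would form together with its (2S,3R)-enantiomer F3 and is separated from it by preparative chiral HPLC.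
   - Hydrogenolysis of F2 under the conditions of step 11 gives 23.

2. Step 2. Face selectivity may be poor, uncatalysed oxidation by the dioxirane may compete, or the acetal-like epoxide may decompose on handling. The fallback replaces asymmetric catalysis by resolution at a robust stage. It sets out from 3 and rejoins the route at 22.
   - 3 is epoxidised with DMDO alone (acetone/CH2Cl2, 0 °C), which gives 5 as a racemate with the (2S,3S)-epoxide F4.
   - The crude racemate is taken through step 10 unchanged.
   - The resulting 22 is separated from the (2S,3R)-heptabenzyl ketal F5 by preparative chiral HPLC on a polysaccharide phase.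

3. Step 9. n-BuLi may add to the chromone (at C4'' or C2'') in competition with bromine–lithium exchange, or the silyl migration may be incomplete. The fallback brings in silicon by palladium catalysis before the phenol is freed. It sets out from 14 and rejoins the route at 20.
   - Bromide 14 is coupled with hexamethyldisilane (Pd2(dba)3, biaryl dialkylphosphine, KF, dioxane/H2O, 100 °C) to give 8-trimethylsilyl-3,5,4'-tri-O-benzyl-7-O-methoxymethylkaempferol F6.
   - The MOM acetal is removed under mild acid chosen to avoid ipso-protodesilylation (PPTS, MeOH, 50 °C), giving 8-trimethylsilyl-3,5,4'-tri-O-benzylkaempferol F7.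
   - Triflation (Tf2O, pyridine, CH2Cl2, 0 °C) gives 20.

**Further compounds**

F1 | step 10 | 3,5,4'-tri-O-benzylkaempferol (free 7-OH) | Oc1cc(OCc3ccccc3)c2c(c1)oc(-c1ccc(OCc3ccccc3)cc1)c(OCc1ccccc1)c2=O
F2 | step 10 | (2R,3S)-hexa-O-benzyl hemiketal (free C3–OH; benzyl ethers on O5, O7, O4', O3'', O5'', O4''') | O=C1c2c(OCc7ccccc7)cc(OCc7ccccc7)cc2O[C@]2(c3ccc(OCc7ccccc7)cc3)c3c(cc(OCc7ccccc7)c4c(=O)c(OCc7ccccc7)c(-c5ccc(OCc7ccccc7)cc5)oc34)O[C@]12O
F3 | step 10 | (2S,3R)-enantiomer of F2 | O=C1c2c(OCc7ccccc7)cc(OCc7ccccc7)cc2O[C@@]2(c3ccc(OCc7ccccc7)cc3)c3c(cc(OCc7ccccc7)c4c(=O)c(OCc7ccccc7)c(-c5ccc(OCc7ccccc7)cc5)oc34)O[C@@]12O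
F4 | step 2 | (2S,3S)-tetra-O-benzylkaempferol 2,3-oxide (enantiomer of 5) | O=C1c2c(OCc7ccccc7)cc(OCc7ccccc7)cc2O[C@@]2(c3ccc(OCc7ccccc7)cc3)O[C@@]12OCc7ccccc7
F5 | step 2 | (2S,3R)-hepta-O-benzyl ketal (enantiomer of 22) | O=C1c2c(OCc7ccccc7)cc(OCc7ccccc7)cc2O[C@@]2(c3ccc(OCc7ccccc7)cc3)c3c(cc(OCc7ccccc7)c4c(=O)c(OCc7ccccc7)c(-c5ccc(OCc7ccccc7)cc5)oc34)O[C@@]12OCc7ccccc7
F6 | step 9 | 8-trimethylsilyl-3,5,4'-tri-O-benzyl-7-O-methoxymethylkaempferol | COCOc1cc(OCc3ccccc3)c2c(c1[Si](C)(C)C)oc(-c1ccc(OCc3ccccc3)cc1)c(OCc1ccccc1)c2=O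
F7 | step 9 | 8-trimethylsilyl-3,5,4'-tri-O-benzylkaempferol (free 7-OH) | Oc1cc(OCc3ccccc3)c2c(c1[Si](C)(C)C)oc(-c1ccc(OCc3ccccc3)cc1)c(OCc1ccccc1)c2=O
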